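Labdane numbering: ring A = C1–C5/C10 (C18 and C19 on C4, C20 on C10). Ring B = C5–C10 (O on C7, C17 = exocyclic CH2 on C8). The side chain C11–C16 sits on C9, and the O–O bridge joins C11 and C15.
Cuts: C15–O (peroxyhemiacetal) and C12=C13 (Wittig); C11–O (singlet oxygen on a C11=C12 enol silane); C9–C10 of ring B (radical ring closure with loss of a sulfonyl group from C17); C8–C9 (Morita–Baylis–Hillman), C7–C8 (Weinreb ketone synthesis), C5–C6 (Johnson–Claisen).
Forward: ring A is bought as enone 1. C6–C9, C11, C12 and C17 are joined as an open chain on C5, and ring B, the last ring of the carbon skeleton, closes in step 8. C13–C16 arrive by olefination, and the seven-membered peroxide ring is the ring tautomer that the 11-hydroperoxy-15-al adopts by itself on unmasking.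
Enabling feature: in ring B the C8=C17 methylene lies between oxygenated C7 and C9, and C9 is bonded to quaternary C10. At the ketone level, C7(=O)–C8(=C17H2)–C9 is a 2-acylallyl group on a tertiary carbon. That is the product pattern of a radical allyl transfer onto a C10 radical, which the C1=C10 alkene of ring A can supply.
Stereochemistry: a CBS reduction sets a helper carbinol at C1, and a suprafacial [3,3] shift carries it to C5. C5 sets C10, and the alkene geometry sets C9, in the chair-like ring closure. C7 comes from axial hydride delivery, C11 from allylic-strain-controlled attack of singlet oxygen, and C15 from equilibration.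

Key step: step 8

Remark: C15 is a peroxyhemiacetal carbon and configurationally labile through ring–chain tautomerism, so the given (15R) form (OH cis to the C11 substituent) is taken to be the one favoured at equilibrium. The dioxepine is treated as this tautomer of a hydroperoxy aldehyde, not as a ring of the carbon skeleton.

Step 1
Reactants: 1 2,4,4-trimethylcyclohex-2-en-1-one
Product: 2 (R)-2,4,4-trimethylcyclohex-2-en-1-ol
Conditions: (S)-Me-CBS oxazaborolidine (cat.), BH3·SMe2, THF, −20 °C; MeOH quench
Reagents that add atoms: none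
Why: In this Corey–Bakshi–Shibata reduction the α-methyl-substituted alkenyl flank acts as the large group, so 1,2-hydride delivery should give the (R)-carbinol at labdane C1, a helper stereocentre that only carries chirality on to C5.

Step 2
Reactants: 2 (R)-2,4,4-trimethylcyclohex-2-en-1-ol
Product: 4 ethyl 2-[(1S)-2,6,6-trimethylcyclohex-2-en-1-yl]acetate, via ketene acetal 3 (not isolated)
Conditions: MeC(OEt)3, EtCO2H (cat.), 140 °C, EtOH distilled off
Reagents that add atoms: triethyl orthoacetate, CCOC(C)(OCC)OCC
Why: The [3,3] shift of this Johnson–Claisen rearrangement is suprafacial on the ring, so the C5–C6 bond forms on the face that held the C1–O bond; this sets C5 (S), moves the alkene to C1=C10 and turns the former ring oxygen into the C7 carbonyl oxygen.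

Step 3
Reactants: 4 ethyl 2-[(1S)-2,6,6-trimethylcyclohex-2-en-1-yl]acetate
Product: 5 N-methoxy-N-methyl-2-[(1S)-2,6,6-trimethylcyclohex-2-en-1-yl]acetamide
Conditions: MeNH(OMe)·HCl, i-PrMgCl, THF, −15 °C
Reagents that add atoms: N,O-dimethylhydroxylamine hydrochloride, CNOC.Cl
Why: Aminolysis of the ester by the magnesium amide (Weinreb amide formation) is standard for unhindered acetates and leaves C5, which is not α to the carbonyl, untouched.

Step 4
Reactants: 5 N-methoxy-N-methyl-2-[(1S)-2,6,6-trimethylcyclohex-2-en-1-yl]acetamide
Product: 6 1-[(1S)-2,6,6-trimethylcyclohex-2-en-1-yl]but-3-en-2-one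
Conditions: vinylMgBr, THF, −78 to 0 °C; poured into cold 1 M HCl
Reagents that add atoms: vinylmagnesium bromide, C=C[Mg]Br
Why: In this Weinreb ketone synthesis the chelated tetrahedral intermediate stops over-addition, and the inverse acidic quench keeps the released amine from adding to the vinyl ketone (C8=C17).

Step 5
Reactants: 6 1-[(1S)-2,6,6-trimethylcyclohex-2-en-1-yl]but-3-en-2-one; 7 3-(tert-butyldimethylsilyloxy)propanal
Product: 8 6-(tert-butyldimethylsilyloxy)-4-hydroxy-3-methylidene-1-[(1S)-2,6,6-trimethylcyclohex-2-en-1-yl]hexan-2-one (both carbinol epimers)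
Conditions: DABCO (0.5 equiv), 7 (2 equiv), dioxane–H2O, 25 °C
Reagents that add atoms: none
Why: In this Morita–Baylis–Hillman reaction the amine adds to C17 and the resulting enolate attacks aldehyde 7 through C8 to form C8–C9; the new carbinol centre does not matter because C9 becomes sp2 in step 7.

Step 6
Reactants: 8 Morita–Baylis–Hillman alcohol
Product: 9 the corresponding C9 acetate (both epimers)
Conditions: Ac2O, pyridine, DMAP (cat.), CH2Cl2, 0 °C
Reagents that add atoms: acetic anhydride, CC(=O)OC(C)=O
Why: Routine acylation of the secondary allylic alcohol supplies the leaving group for the allylic transposition.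

Step 7
Reactants: 9 Morita–Baylis–Hillman acetate
Product: 10 (3Z)-6-(tert-butyldimethylsilyloxy)-3-[(phenylsulfonyl)methyl]-1-[(1S)-2,6,6-trimethylcyclohex-2-en-1-yl]hex-3-en-2-one
Conditions: PhSO2Na, DMF, 25 °C
Reagents that add atoms: sodium benzenesulfinate, [Na+].[O-]S(=O)c1ccccc1
Why: SN2′ displacement of a Morita–Baylis–Hillman acetate by the sulfur of sulfinate is well known and should give the more stable trisubstituted enone, with C11 trans to the C7 acyl group and cis to C17 (Z by the priority rules).

Step 8
Reactants: 10 (3Z)-allyl sulfone enone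
Product: 11 12-(tert-butyldimethylsilyloxy)-13,14,15,16-tetranorlabd-8(17)-en-7-one (trans-decalin, 5α-H, 9α-H, 10β-CH3)
Conditions: Fe(acac)3 (0.5 equiv), PhSiH3 (2 equiv, syringe pump), EtOH (0.005 M), 60 °C
Reagents that add atoms: none
Why: Proposed new method: An iron hydride made from Fe(acac)3 and PhSiH3 should hand a hydrogen atom to C1 of the only electron-neutral alkene (C1=C10), and the nucleophilic tertiary C10 radical then adds to C9, the β-carbon of the enone, after which the C8 radical ejects the phenylsulfonyl radical from C17 (or is first reduced by divalent iron to the enolate, which expels sulfinate), so that both paths end in the C8=C17 methylene next to the C7 ketone while the sulfonyl radical takes up the electron that returns trivalent iron. The closest known reaction types are the iron-catalysed hydrogen-atom-transfer Giese coupling of alkenes with enones, the hydroallylation of alkenes with Morita–Baylis–Hillman adducts under the same conditions and radical allyl transfer from 2-acylallyl sulfones (SH2′); new are the ring-closing use and the β-substituted acceptor terminus. Ring B closes in the 6-endo-trig mode (C10 to C9, with C8=C9 inside the new ring), since the 5-exo alternative would have to attack the fully substituted, polarity-mismatched C8. C10 is controlled by C5: with the C5 side chain equatorial on the ring A chair, the chain reaches the radical lobe on the side of H5, which leaves the methyl group axial and gives the trans-decalin, as in the second ring closure of radical polyene cyclisations that pass through the same type of C10 radical. C9 is controlled by the alkene geometry, because C11 stands trans to C7 in 10 and therefore becomes equatorial (H9 α) in the chair-like transition state. The step needs hydrogen-atom transfer to the donor alkene rather than to the acceptor, which the electronic difference between the two alkenes secures, and ring closure faster than capture by the product enone, which high dilution and slow silane addition secure.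

Step 9
Reactants: 11 7-ketone
Product: 13 13,14,15,16-tetranorlabd-8(17)-ene-7β,12-diol, via silyl ether alcohol 12 (not isolated)
Conditions: NaBH4, CeCl3·7H2O, MeOH, −78 to 0 °C; then 1 M aq HCl, 0 to 25 °C
Reagents that add atoms: none
Why: Luche reduction gives clean 1,2-reduction of the α-methylene ketone, axial hydride delivery from the α face (past only H5 and H9) should set the equatorial 7β-alcohol, and the dilute acid then cleaves only the primary silyl ether.

Step 10
Reactants: 13 7β,12-diol
Product: 14 7β-hydroxy-13,14,15,16-tetranorlabd-8(17)-en-12-al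
Conditions: TEMPO (10 mol %), PhI(OAc)2, CH2Cl2, 25 °C
Reagents that add atoms: none
Why: Oxoammonium (TEMPO) oxidation is sterically selective for the primary alcohol over the hindered secondary allylic C7 alcohol and stops at the aldehyde.

Step 11
Reactants: 14 hydroxy aldehyde
Product: 15 (11Z)-7β,12-bis(triethylsilyloxy)-13,14,15,16-tetranorlabda-8(17),11-diene
Conditions: Et3N (5 equiv), then TESOTf (2.5 equiv), CH2Cl2, −78 to 0 °C
Reagents that add atoms: triethylsilyl trifluoromethanesulfonate, CC[Si](CC)(CC)OS(=O)(=O)C(F)(F)F
Why: Soft enolisation of the aldehyde with silyl triflate and amine gives mainly the Z enol silane and protects the 7β-alcohol in the same operation; adding base first prevents an acid-induced carbonyl-ene reaction with C8=C17.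

Step 12
Reactants: 15 bis-silyl enol ether
Product: 16 7β-(triethylsilyloxy)-11-(triethylsilylperoxy)-13,14,15,16-tetranorlabd-8(17)-en-12-al (C11 arranged as in the target; 11R by the priority rules in this compound)
Conditions: O2, tetraphenylporphyrin (cat.), hν (visible), CH2Cl2, −78 °C
Reagents that add atoms: dioxygen, O=O
Why: In this photooxygenation of a silyl enol ether (the silatropic variant of the Schenck ene reaction) singlet oxygen bonds to the nucleophilic C11 and the silyl group moves to the terminal peroxy oxygen, freeing the C12 aldehyde; allylic 1,3-strain in the Z enol ether holds H9 in the alkene plane, so oxygen should arrive from the flat C8(=C17) flank rather than the quaternary C10 flank, and the 1,1-disubstituted C8=C17 alkene is far less reactive.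

Step 13
Reactants: 17 3-bromo-1,1-dimethoxypropane; 18 triphenylphosphine
Product: 19 (3,3-dimethoxypropyl)triphenylphosphonium bromide
Conditions: MeCN, reflux
Reagents that add atoms: none
Why: SN2 quaternisation of the phosphine by a primary bromide is standard phosphonium salt formation.

Step 14
Reactants: 19 phosphonium bromide
Product: 21 4,4-dimethoxy-2-(triphenylphosphoranylidene)butanal, via phosphorus ylide 20 (not isolated)
Conditions: KOt-Bu, THF, 0 °C; then HCO2Et, 0 to 25 °C
Reagents that add atoms: ethyl formate, CCOC=O
Why: C-formylation of a non-stabilised ylide by a formate ester is a known route to α-formyl ylides; the released ethoxide deprotonates the acylated salt to give the stabilised ylide that carries C13–C16.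

Step 15
Reactants: 16 α-silylperoxy aldehyde; 21 formyl ylide
Product: 22 (11S,12E)-15,15-dimethoxy-7β-(triethylsilyloxy)-11-(triethylsilylperoxy)labda-8(17),12-dien-16-al
Conditions: 21 (1.5 equiv), CH2Cl2, 25 °C, dark
Reagents that add atoms: none
Why: Wittig olefination of protected α-peroxy aldehydes with stabilised ylides is known to preserve the O–O bond; the weakly basic α-substituted formyl ylide should place C11 trans to the formyl group (E), which is cis to C14 as the later ring needs.

Step 16
Reactants: 22 protected peroxy enal
Product: 24 CNP0269954.2 (target), via open hydroperoxy dialdehyde 23 (not isolated)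
Conditions: AcOH–THF–H2O (3:1:1), 25 °C
Reagents that add atoms: water, O
Why: Mild aqueous acid removes both triethylsilyl groups and hydrolyses the dimethyl acetal, and the freed C11 hydroperoxide, held cis to C14 by the E alkene, adds to the C15 aldehyde (peroxyhemiacetal formation) but cannot reach the trans-disposed C16 aldehyde; base is avoided because H11 invites Kornblum–DeLaMare fragmentation, and C15 settles by equilibration.

Compound list
1 | 2,4,4-trimethylcyclohex-2-en-1-one | CC1=CC(C)(C)CCC1=O | starting material
2 | (R)-2,4,4-trimethylcyclohex-2-en-1-ol | O[C@@H]1CCC(C)(C)C=C1C | intermediate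
3 | (R)-1-ethoxyvinyl 2,4,4-trimethylcyclohex-2-enyl ether (ketene acetal) | C=C(OCC)O[C@@H]1CCC(C)(C)C=C1C | intermediate
4 | ethyl 2-[(1S)-2,6,6-trimethylcyclohex-2-en-1-yl]acetate | CCOC(=O)C[C@@H]1C(C)=CCCC1(C)C | intermediate
5 | N-methoxy-N-methyl-2-[(1S)-2,6,6-trimethylcyclohex-2-en-1-yl]acetamide | CON(C)C(=O)C[C@@H]1C(C)=CCCC1(C)C | intermediate
6 | 1-[(1S)-2,6,6-trimethylcyclohex-2-en-1-yl]but-3-en-2-one | C=CC(=O)C[C@@H]1C(C)=CCCC1(C)C | intermediate
7 | 3-(tert-butyldimethylsilyloxy)propanal | O=CCCO[Si](C)(C)C(C)(C)C | starting material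
8 | Morita–Baylis–Hillman alcohol (carbinol epimers) | C=C(C(O)CCO[Si](C)(C)C(C)(C)C)C(=O)C[C@@H]1C(C)=CCCC1(C)C | intermediate
9 | Morita–Baylis–Hillman acetate (epimers) | C=C(C(OC(C)=O)CCO[Si](C)(C)C(C)(C)C)C(=O)C[C@@H]1C(C)=CCCC1(C)C | intermediate
10 | (3Z)-allyl sulfone enone | O=C(C[C@@H]1C(C)=CCCC1(C)C)/C(CS(=O)(=O)c1ccccc1)=C/CCO[Si](C)(C)C(C)(C)C | intermediate
11 | 12-(tert-butyldimethylsilyloxy)-13,14,15,16-tetranorlabd-8(17)-en-7-one | C=C1[C@H](CCO[Si](C)(C)C(C)(C)C)[C@@]2(C)CCCC(C)(C)[C@@H]2CC1=O | intermediate
12 | 12-(tert-butyldimethylsilyloxy)-13,14,15,16-tetranorlabd-8(17)-en-7β-ol | C=C1[C@H](CCO[Si](C)(C)C(C)(C)C)[C@@]2(C)CCCC(C)(C)[C@@H]2C[C@@H]1O | intermediate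
13 | 13,14,15,16-tetranorlabd-8(17)-ene-7β,12-diol | C=C1[C@H](CCO)[C@@]2(C)CCCC(C)(C)[C@@H]2C[C@@H]1O | intermediate
14 | 7β-hydroxy-13,14,15,16-tetranorlabd-8(17)-en-12-al | C=C1[C@H](CC=O)[C@@]2(C)CCCC(C)(C)[C@@H]2C[C@@H]1O | intermediate
15 | (11Z)-7β,12-bis(triethylsilyloxy)-13,14,15,16-tetranorlabda-8(17),11-diene | C=C1[C@H](/C=C\O[Si](CC)(CC)CC)[C@@]2(C)CCCC(C)(C)[C@@H]2C[C@@H]1O[Si](CC)(CC)CC | intermediate
16 | 7β-(triethylsilyloxy)-11-(triethylsilylperoxy)-13,14,15,16-tetranorlabd-8(17)-en-12-al | C=C1[C@H]([C@@H](OO[Si](CC)(CC)CC)C=O)[C@@]2(C)CCCC(C)(C)[C@@H]2C[C@@H]1O[Si](CC)(CC)CC | intermediate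
17 | 3-bromo-1,1-dimethoxypropane | COC(CCBr)OC | starting material
18 | triphenylphosphine | c1ccc(cc1)P(c1ccccc1)c1ccccc1 | starting material
19 | (3,3-dimethoxypropyl)triphenylphosphonium bromide | COC(CC[P+](c1ccccc1)(c1ccccc1)c1ccccc1)OC.[Br-] | intermediate
20 | (3,3-dimethoxypropylidene)triphenylphosphorane | COC(CC=P(c1ccccc1)(c1ccccc1)c1ccccc1)OC | intermediate
21 | 4,4-dimethoxy-2-(triphenylphosphoranylidene)butanal | COC(CC(C=O)=P(c1ccccc1)(c1ccccc1)c1ccccc1)OC | intermediate
22 | (11S,12E)-15,15-dimethoxy-7β-(triethylsilyloxy)-11-(triethylsilylperoxy)labda-8(17),12-dien-16-al | C=C1[C@H]([C@@H](OO[Si](CC)(CC)CC)/C=C(/C=O)CC(OC)OC)[C@@]2(C)CCCC(C)(C)[C@@H]2C[C@@H]1O[Si](CC)(CC)CC | intermediate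
23 | (11S,12E)-11-hydroperoxy-7β-hydroxylabda-8(17),12-diene-15,16-dial | C=C1[C@H]([C@@H](OO)/C=C(/C=O)CC=O)[C@@]2(C)CCCC(C)(C)[C@@H]2C[C@@H]1O | intermediate
24 | CNP0269954.2, the 11,15-peroxyhemiacetal of 23 (11S,15R; 7β-OH) | C=C1[C@H]([C@@H]2C=C(C=O)C[C@H](O)OO2)[C@@]2(C)CCCC(C)(C)[C@@H]2C[C@@H]1O | target

Total step count: 16. Longest linear sequence: 14 (steps 1–12, 15, 16).

Steps most likely to fail

Step 8 (labelled step).
- What may go wrong: the C10 radical captures hydrogen before it closes the ring; hydrogen-atom or hydride transfer reaches the acceptor; the reducing medium or further radicals consume the α-methylene ketone; the expelled sulfinate adds back; or closure gives the cis ring fusion.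
- Fallback (known chemistry, no hydride source): the same C10 radical is made by redox-neutral visible-light photoredox fragmentation of a tertiary alkyl cesium oxalate. This is a known way to form quaternary carbons by conjugate addition and by addition–elimination on allylic acceptors.
- The fallback sets out from 5. Mukaiyama hydration (Mn(dpm)3, PhSiH3, O2, i-PrOH) of the C1=C10 alkene gives the tertiary C10 alcohol F1 (C10 epimers, of no consequence). Excess vinylMgBr gives the hydroxy vinyl ketone F2, and the Morita–Baylis–Hillman reaction with 7 gives the diol F3. Ac2O/pyridine acetylates only the secondary alcohol to give the acetate F4, and PhSO2Na gives the hydroxy allyl sulfone F5. Methyl chlorooxoacetate with DMAP gives the mixed oxalate F6, and one equivalent of aqueous CsOH gives the cesium oxalate F7.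
- Blue-LED irradiation with Ir[dF(CF3)ppy]2(dtbbpy)PF6 in DME–DMF then releases two CO2 and the C10 radical, which closes ring B as in step 8. The expelled sulfonyl radical is reduced to sulfinate by the reduced photocatalyst. The route is rejoined at 11.

Step 12.
- What may go wrong: poor facial selectivity at C11, or [2+2] addition of oxygen followed by cleavage of the C11–C12 bond instead of silyl migration.
- Fallback: catalyst control through an enamine replaces substrate control through the enol silane.
- The fallback sets out from 14. TESCl/imidazole gives the 7-O-silyl aldehyde F8. The known amino-acid-catalysed α-oxidation of aldehydes by singlet oxygen follows (proline-type amine of the matched absolute configuration, O2, tetraphenylporphyrin, hν, DMF, 0 °C) and gives the α-hydroperoxy aldehyde F9. TESOTf/2,6-lutidine silylates the hydroperoxide, and the route is rejoined at 16.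

Step 15.
- What may go wrong: slow olefination of the hindered aldehyde by the weakly nucleophilic formyl ylide, which leaves time for base-induced loss of the peroxide at C11.
- Fallback: a more nucleophilic ester-stabilised ylide is used, followed by redox adjustment that preserves the peroxide.
- The fallback sets out from 19 and 16. Ylide 20, made from 19 with KOt-Bu, is acylated with methyl chloroformate to give the ester ylide F10. Its Wittig reaction with 16 gives the E enoate F11. i-Bu2AlH in CH2Cl2 at −78 °C gives the allylic alcohol F12, and MnO2 oxidises it to the enal. The route is rejoined at 22.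

Further compounds
F1 | step 8 | 2-[(1S)-2-hydroxy-2,6,6-trimethylcyclohexyl]-N-methoxy-N-methylacetamide (C10 epimers) | CON(C)C(=O)C[C@@H]1C(C)(O)CCCC1(C)C
F2 | step 8 | 1-[(1S)-2-hydroxy-2,6,6-trimethylcyclohexyl]but-3-en-2-one | C=CC(=O)C[C@@H]1C(C)(O)CCCC1(C)C
F3 | step 8 | Morita–Baylis–Hillman diol | C=C(C(O)CCO[Si](C)(C)C(C)(C)C)C(=O)C[C@@H]1C(C)(O)CCCC1(C)C
F4 | step 8 | secondary acetate of F3 | C=C(C(OC(C)=O)CCO[Si](C)(C)C(C)(C)C)C(=O)C[C@@H]1C(C)(O)CCCC1(C)C
F5 | step 8 | (3Z)-hydroxy allyl sulfone enone | O=C(C[C@@H]1C(C)(O)CCCC1(C)C)/C(CS(=O)(=O)c1ccccc1)=C/CCO[Si](C)(C)C(C)(C)C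
F6 | step 8 | tertiary alkyl methyl oxalate of F5 | O=C(C[C@@H]1C(C)(OC(=O)C(=O)OC)CCCC1(C)C)/C(CS(=O)(=O)c1ccccc1)=C/CCO[Si](C)(C)C(C)(C)C
F7 | step 8 | tertiary alkyl cesium oxalate | O=C(C[C@@H]1C(C)(OC(=O)C(=O)[O-])CCCC1(C)C)/C(CS(=O)(=O)c1ccccc1)=C/CCO[Si](C)(C)C(C)(C)C.[Cs+]
F8 | step 12 | 7β-(triethylsilyloxy)-13,14,15,16-tetranorlabd-8(17)-en-12-al | C=C1[C@H](CC=O)[C@@]2(C)CCCC(C)(C)[C@@H]2C[C@@H]1O[Si](CC)(CC)CC
F9 | step 12 | 11-hydroperoxy-7β-(triethylsilyloxy)-13,14,15,16-tetranorlabd-8(17)-en-12-al | C=C1[C@H]([C@@H](OO)C=O)[C@@]2(C)CCCC(C)(C)[C@@H]2C[C@@H]1O[Si](CC)(CC)CC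
F10 | step 15 | methyl 4,4-dimethoxy-2-(triphenylphosphoranylidene)butanoate | COC(=O)C(CC(OC)OC)=P(c1ccccc1)(c1ccccc1)c1ccccc1
F11 | step 15 | methyl (11S,12E)-15,15-dimethoxy-7β-(triethylsilyloxy)-11-(triethylsilylperoxy)labda-8(17),12-dien-16-oate | C=C1[C@H]([C@@H](OO[Si](CC)(CC)CC)/C=C(/C(=O)OC)CC(OC)OC)[C@@]2(C)CCCC(C)(C)[C@@H]2C[C@@H]1O[Si](CC)(CC)CC
F12 | step 15 | (11S,12E)-15,15-dimethoxy-7β-(triethylsilyloxy)-11-(triethylsilylperoxy)labda-8(17),12-dien-16-ol | C=C1[C@H]([C@@H](OO[Si](CC)(CC)CC)/C=C(/CO)CC(OC)OC)[C@@]2(C)CCCC(C)(C)[C@@H]2C[C@@H]1O[Si](CC)(CC)CC
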